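Everything rests on cutting the two aryl–CH2 bonds that hold the prenyl groups at C2' and C3' of ring B. These neighbouring carbons sit beside the C4'/C5' catechol in the pattern in which vanillin takes up two bromines, so the coupling substrate is a fully MOM-protected 2',3'-dibromoflavonol that already carries the 1,1-dimethylallyl group at C8 of ring A. One twofold, linear-selective Suzuki–Miyaura coupling with prenylboronic acid pinacol ester then installs both side chains, and acidic methanolysis frees the five hydroxyls. The dibromide comes from a dibromocatechol aldehyde and a reverse-prenylated phloroacetophenone (para-blocked aromatic Claisen rearrangement) by chalcone formation, Algar–Flynn–Oyamada closure and 3-O-protection.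

Key step: step 10

Remark: compounds 9 and 13 are racemic in-flask intermediates whose stereocentres disappear within the same step; the target has no stereocentre.
Remark: in step 10 the less hindered C3'–Br is assumed to couple first (compound 17); the opposite order would converge on the same product.

Step 1
Reactants: 1 vanillin
Product: 3 5,6-dibromovanillin (2,3-dibromo-4-hydroxy-5-methoxybenzaldehyde), via 5-bromovanillin 2 (not isolated)
Conditions: Br2 (2.3 equiv), Fe powder (cat.), AcOH, rt → 50 °C
Reagents that add atoms: bromine, BrBr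
Why: Electrophilic aromatic bromination, in which the phenol directs the first bromine ortho to itself (C5) and the second enters at C6, para to the methoxy group, because C2 between the formyl and methoxy groups is the most hindered and least activated site.

Step 2
Reactants: 3 5,6-dibromovanillin
Product: 4 2,3-dibromo-4,5-dihydroxybenzaldehyde
Conditions: BBr3 (3 equiv), CH2Cl2, −78 °C → rt; then H2O
Reagents that add atoms: none
Why: Lewis acid cleavage of an aryl methyl ether, in which BBr3 binds the methoxy oxygen and bromide removes the methyl group by SN2 displacement, while the aryl bromides are inert and the aldehyde is restored on aqueous work-up.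

Step 3
Reactants: 4 2,3-dibromo-4,5-dihydroxybenzaldehyde
Product: 5 2,3-dibromo-4,5-bis(methoxymethoxy)benzaldehyde
Conditions: MOMCl (3 equiv), i-Pr2NEt, CH2Cl2, 0 °C → rt
Reagents that add atoms: chloromethyl methyl ether, COCCl
Why: Williamson-type O-alkylation of both catechol hydroxyls with the reactive α-chloro ether gives base-stable acetal ethers that mask the catechol through the condensation, oxidation and coupling steps.

Step 4
Reactants: 6 2,4,6-trihydroxyacetophenone; 7 prenyl bromide (1.0 equiv)
Product: 8 1-[2,6-dihydroxy-4-(3-methylbut-2-enyloxy)phenyl]ethanone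
Conditions: K2CO3 (1.1 equiv), acetone, rt → 40 °C
Reagents that add atoms: none
Why: Williamson etherification under weak base, in which the 4-OH (para to the acetyl group and not engaged in the hydrogen bond to the carbonyl) is the most acidic and accessible hydroxyl, so one equivalent of halide in acetone should alkylate it preferentially on oxygen.

Step 5
Reactants: 8 1-[2,6-dihydroxy-4-(3-methylbut-2-enyloxy)phenyl]ethanone
Product: 10 1-[2,4,6-trihydroxy-3-(2-methylbut-3-en-2-yl)phenyl]ethanone, via cyclohexadienone 9 (not isolated)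
Conditions: PhNEt2, 190 °C, Ar, sealed tube
Reagents that add atoms: none
Why: Aromatic Claisen rearrangement ([3,3]-sigmatropic shift) in a substrate whose two ortho carbons are equivalent and whose para carbon carries the acetyl group, so dienone 9 cannot relay the allyl unit by a Cope shift to a free para position (the path that turns prenyl ethers ortho to the acyl group into linear para-prenyl phenols) and can only enolise to the single 1,1-dimethylallyl phenol, the basic solvent holding back acid-mediated ring closure onto the flanking hydroxyls.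

Step 6
Reactants: 10 1-[2,4,6-trihydroxy-3-(2-methylbut-3-en-2-yl)phenyl]ethanone
Product: 11 1-[2-hydroxy-4,6-bis(methoxymethoxy)-3-(2-methylbut-3-en-2-yl)phenyl]ethanone
Conditions: MOMCl (2.2 equiv), i-Pr2NEt, CH2Cl2, 0 °C → rt
Reagents that add atoms: chloromethyl methyl ether, COCCl
Why: Selective O-alkylation, in which the 2-OH is wedged between the acetyl group and the quaternary carbon and is held in the hydrogen bond to the carbonyl, so amine-base MOM protection should stop after the 4-OH and 6-OH, the pattern generally seen with 3-alkylphloroacetophenones.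

Step 7
Reactants: 11 1-[2-hydroxy-4,6-bis(methoxymethoxy)-3-(2-methylbut-3-en-2-yl)phenyl]ethanone; 5 2,3-dibromo-4,5-bis(methoxymethoxy)benzaldehyde
Product: 12 (E)-3-[2,3-dibromo-4,5-bis(methoxymethoxy)phenyl]-1-[2-hydroxy-4,6-bis(methoxymethoxy)-3-(2-methylbut-3-en-2-yl)phenyl]prop-2-en-1-one
Conditions: KOH, EtOH–H2O, rt
Reagents that add atoms: none
Why: Claisen–Schmidt (crossed aldol) condensation, in which the methyl ketone enolate adds to the non-enolisable aldehyde and E1cB loss of hydroxide gives the conjugated E-enone under thermodynamic control, the MOM ethers and aryl bromides being stable to hydroxide at room temperature.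

Step 8
Reactants: 12 the 2'-hydroxychalcone
Product: 14 2-[2,3-dibromo-4,5-bis(methoxymethoxy)phenyl]-3-hydroxy-5,7-bis(methoxymethoxy)-8-(2-methylbut-3-en-2-yl)chromen-4-one, via trans-dihydroflavonol 13 (not isolated)
Conditions: H2O2 (30% aq), NaOH (aq), MeOH–THF, 0 °C → rt
Reagents that add atoms: hydrogen peroxide, OO
Why: Algar–Flynn–Oyamada reaction, in which alkaline hydrogen peroxide turns the 2'-hydroxychalcone by 6-endo phenoxide attack at the β-carbon and α-hydroxylation into dihydroflavonol 13, which is oxidised further in the same flask to the flavonol; the isolated vinyl group, the acetals and the bromides do not react with hydroperoxide anion, and the low temperature is chosen to hold back the aurone pathway known for 6'-alkoxychalcones.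

Step 9
Reactants: 14 the 3-hydroxyflavone
Product: 15 2-[2,3-dibromo-4,5-bis(methoxymethoxy)phenyl]-3,5,7-tris(methoxymethoxy)-8-(2-methylbut-3-en-2-yl)chromen-4-one
Conditions: MOMCl, i-Pr2NEt, CH2Cl2, 0 °C → reflux
Reagents that add atoms: chloromethyl methyl ether, COCCl
Why: O-Alkylation of the acidic, carbonyl-chelated 3-hydroxyl removes the one free, oxidation-prone and palladium-binding site before the coupling and makes all five protecting groups identical for a single final deprotection.

Step 10
Reactants: 15 the penta-O-MOM 2',3'-dibromoflavonol; 16 prenylboronic acid pinacol ester (4 equiv)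
Product: 18 penta-O-MOM broussoflavonol C, via monoprenyl bromide 17 (not isolated)
Conditions: Pd(OAc)2 (10 mol %), t-BuXPhos (20 mol %), K3PO4 (aq), THF, 40 → 60 °C, degassed
Reagents that add atoms: none
Why: Zerovalent palladium, formed in the flask from Pd(OAc)2 and the phosphine, inserts into each aryl C–Br bond; base-assisted transmetalation of the prenylboronate gives an aryl(allyl) complex of divalent palladium whose tertiary and primary σ-allyl forms interconvert through the π-allyl complex, and reductive elimination from the primary form makes the aryl–CH2 bond. The closest known reaction type is the ligand-controlled α-selective Suzuki–Miyaura coupling of aryl bromides with 3,3-disubstituted allylboronates, here run twice on one ring. No ring is closed and no stereocentre is formed. The selectivity needed is linear over branched attachment at both carbons, which the bulky di-tert-butyl biarylphosphine secures by disfavouring the crowded tertiary σ-allyl intermediate, helped by the two ortho substituents that flank each bromide. Site selectivity is not in question because C2' and C3' are fixed by the bromines, the C8 vinyl group offers palladium no leaving group, and the five MOM ethers and the chromone tolerate aqueous phosphate. An excess of boronate is used so that intermediate 17 is carried on to 18.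

Step 11
Reactants: 18 penta-O-MOM broussoflavonol C
Product: 19 broussoflavonol C
Conditions: HCl (3 M aq), MeOH–THF, rt → 40 °C, stopped when the last MOM ether is gone
Reagents that add atoms: none
Why: Acid-catalysed acetal methanolysis (transacetalisation to dimethoxymethane) frees all five phenols under conditions that are used for other MOM-protected prenylflavonoids and are mild enough to leave the prenyl and vinyl double bonds unprotonated, so no ring closure onto the neighbouring hydroxyls is expected.

Compound list
1 | vanillin (4-hydroxy-3-methoxybenzaldehyde) | COc1cc(C=O)ccc1O | starting material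
2 | 5-bromovanillin (3-bromo-4-hydroxy-5-methoxybenzaldehyde) | COc1cc(C=O)cc(Br)c1O | intermediate (not isolated)
3 | 5,6-dibromovanillin (2,3-dibromo-4-hydroxy-5-methoxybenzaldehyde) | COc1cc(C=O)c(Br)c(Br)c1O | intermediate
4 | 2,3-dibromo-4,5-dihydroxybenzaldehyde | O=Cc1cc(O)c(O)c(Br)c1Br | intermediate
5 | 2,3-dibromo-4,5-bis(methoxymethoxy)benzaldehyde | COCOc1cc(C=O)c(Br)c(Br)c1OCOC | intermediate
6 | 2,4,6-trihydroxyacetophenone | CC(=O)c1c(O)cc(O)cc1O | starting material
7 | prenyl bromide (1-bromo-3-methylbut-2-ene) | CC(C)=CCBr | starting material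
8 | 1-[2,6-dihydroxy-4-(3-methylbut-2-enyloxy)phenyl]ethanone | CC(=O)c1c(O)cc(OCC=C(C)C)cc1O | intermediate
9 | 4-acetyl-3,5-dihydroxy-6-(2-methylbut-3-en-2-yl)cyclohexa-2,4-dien-1-one (racemic) | CC(=O)C1=C(O)C(C(C)(C)C=C)C(=O)C=C1O | intermediate (not isolated)
10 | 1-[2,4,6-trihydroxy-3-(2-methylbut-3-en-2-yl)phenyl]ethanone | CC(=O)c1c(O)cc(O)c(C(C)(C)C=C)c1O | intermediate
11 | 1-[2-hydroxy-4,6-bis(methoxymethoxy)-3-(2-methylbut-3-en-2-yl)phenyl]ethanone | CC(=O)c1c(O)c(C(C)(C)C=C)c(OCOC)cc1OCOC | intermediate
12 | (E)-3-[2,3-dibromo-4,5-bis(methoxymethoxy)phenyl]-1-[2-hydroxy-4,6-bis(methoxymethoxy)-3-(2-methylbut-3-en-2-yl)phenyl]prop-2-en-1-one | C=CC(C)(C)c1c(OCOC)cc(OCOC)c(C(=O)/C=C/c2cc(OCOC)c(OCOC)c(Br)c2Br)c1O | intermediate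
13 | trans-2-[2,3-dibromo-4,5-bis(methoxymethoxy)phenyl]-3-hydroxy-5,7-bis(methoxymethoxy)-8-(2-methylbut-3-en-2-yl)chroman-4-one (racemic, the 2R,3R enantiomer drawn) | C=CC(C)(C)c1c(OCOC)cc(OCOC)c2C(=O)[C@H](O)[C@@H](c3cc(OCOC)c(OCOC)c(Br)c3Br)Oc12 | intermediate (not isolated)
14 | 2-[2,3-dibromo-4,5-bis(methoxymethoxy)phenyl]-3-hydroxy-5,7-bis(methoxymethoxy)-8-(2-methylbut-3-en-2-yl)chromen-4-one | C=CC(C)(C)c1c(OCOC)cc(OCOC)c2c(=O)c(O)c(-c3cc(OCOC)c(OCOC)c(Br)c3Br)oc12 | intermediate
15 | 2-[2,3-dibromo-4,5-bis(methoxymethoxy)phenyl]-3,5,7-tris(methoxymethoxy)-8-(2-methylbut-3-en-2-yl)chromen-4-one (penta-O-MOM 2',3'-dibromoflavonol) | C=CC(C)(C)c1c(OCOC)cc(OCOC)c2c(=O)c(OCOC)c(-c3cc(OCOC)c(OCOC)c(Br)c3Br)oc12 | intermediate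
16 | prenylboronic acid pinacol ester (4,4,5,5-tetramethyl-2-(3-methylbut-2-enyl)-1,3,2-dioxaborolane) | CC(C)=CCB1OC(C)(C)C(C)(C)O1 | starting material
17 | 2-[2-bromo-4,5-bis(methoxymethoxy)-3-(3-methylbut-2-enyl)phenyl]-3,5,7-tris(methoxymethoxy)-8-(2-methylbut-3-en-2-yl)chromen-4-one | C=CC(C)(C)c1c(OCOC)cc(OCOC)c2c(=O)c(OCOC)c(-c3cc(OCOC)c(OCOC)c(CC=C(C)C)c3Br)oc12 | intermediate (not isolated)
18 | 2-[4,5-bis(methoxymethoxy)-2,3-bis(3-methylbut-2-enyl)phenyl]-3,5,7-tris(methoxymethoxy)-8-(2-methylbut-3-en-2-yl)chromen-4-one (penta-O-MOM broussoflavonol C) | C=CC(C)(C)c1c(OCOC)cc(OCOC)c2c(=O)c(OCOC)c(-c3cc(OCOC)c(OCOC)c(CC=C(C)C)c3CC=C(C)C)oc12 | intermediate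
19 | broussoflavonol C (2-[4,5-dihydroxy-2,3-bis(3-methylbut-2-enyl)phenyl]-3,5,7-trihydroxy-8-(2-methylbut-3-en-2-yl)chromen-4-one) | C=CC(C)(C)c1c(O)cc(O)c2c(=O)c(O)c(-c3cc(O)c(O)c(CC=C(C)C)c3CC=C(C)C)oc12 | target

Total step count: 11.
Longest linear sequence: 8 steps (6 → 19 through steps 4–11; the aldehyde branch 1 → 19 through steps 1–3 and 7–11 is equally long).

Steps most likely to fail

1. Step 10 (twofold coupling). After the first prenyl group is in place the remaining bromide is flanked on both sides, so oxidative addition and transmetalation may stall. Protodebromination, or reductive elimination from the tertiary allyl terminus giving a branched side chain, may then take over. The fallback moves the twofold prenylation to the small, formyl-activated aldehyde and sets out from 5. A double Stille coupling with tributyl(3-methylbut-2-enyl)stannane (Pd(PPh3)4, DMF, 100 °C; the tin reagent does not add to the aldehyde) should give 4,5-bis(methoxymethoxy)-2,3-bis(3-methylbut-2-enyl)benzaldehyde F1. Claisen–Schmidt condensation of F1 with acetophenone 11 (KOH, EtOH) should give the diprenyl 2'-hydroxychalcone F2. Algar–Flynn–Oyamada oxidation (H2O2, NaOH, MeOH–THF; trisubstituted alkenes are inert to alkaline peroxide) should then pass through the trans-dihydroflavonol F3 (not isolated) to the diprenyl 3-hydroxyflavone F4. MOMCl/i-Pr2NEt caps the 3-OH and the fallback comes back to the route at 18.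

2. Step 8 (Algar–Flynn–Oyamada closure). The phenoxide may attack the α-carbon of the oxidised enone and close the five-membered aurone ring, a diversion favoured by the 6'-alkoxy group and by the twisted ortho-bromo aryl ring. The fallback separates ring closure from oxygenation and sets out from chalcone 12. NaOAc in refluxing EtOH closes it by oxa-Michael addition to the racemic 5,7-bis(methoxymethoxy)flavanone F5. I2 in pyridine at 90 °C dehydrogenates this to the flavone F6. C3 lithiation with LiN(i-Pr)2 (THF, −78 °C) and trapping with B(OMe)3 give the 3-(dimethoxyboryl)flavone F7 (not isolated), and oxidation with H2O2 comes back to the route at flavonol 14.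

3. Step 6 (selective bis-protection). Discrimination between the two acetyl-flanking hydroxyls may be poor, or alkylation of the 4-OH next to the quaternary carbon may be sluggish, giving regioisomeric or incomplete protection. The fallback fixes the free hydroxyl before the rearrangement and sets out from 8. MOMCl (1.1 equiv)/i-Pr2NEt protects one of the two equivalent ortho hydroxyls while the other stays chelated, giving 1-[2-hydroxy-6-(methoxymethoxy)-4-(3-methylbut-2-enyloxy)phenyl]ethanone F8. Claisen rearrangement (PhNEt2, 190 °C) through the 6-(2-methylbut-3-en-2-yl)cyclohexa-2,4-dienone F9 (not isolated) is expected at C3, between the chelated hydroxyl and the ether oxygen, because the chelate fixes the C3=C4 double bond and the MOM group beside the acetyl methyl crowds C5. This gives 1-[2,4-dihydroxy-6-(methoxymethoxy)-3-(2-methylbut-3-en-2-yl)phenyl]ethanone F10. MOM protection of the single non-chelated 4-OH (MOMCl, i-Pr2NEt) comes back to the route at 11.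

Further compounds
F1 | step 10 | 4,5-bis(methoxymethoxy)-2,3-bis(3-methylbut-2-enyl)benzaldehyde | COCOc1cc(C=O)c(CC=C(C)C)c(CC=C(C)C)c1OCOC
F2 | step 10 | (E)-3-[4,5-bis(methoxymethoxy)-2,3-bis(3-methylbut-2-enyl)phenyl]-1-[2-hydroxy-4,6-bis(methoxymethoxy)-3-(2-methylbut-3-en-2-yl)phenyl]prop-2-en-1-one | C=CC(C)(C)c1c(OCOC)cc(OCOC)c(C(=O)/C=C/c2cc(OCOC)c(OCOC)c(CC=C(C)C)c2CC=C(C)C)c1O
F3 | step 10 | trans-2-[4,5-bis(methoxymethoxy)-2,3-bis(3-methylbut-2-enyl)phenyl]-3-hydroxy-5,7-bis(methoxymethoxy)-8-(2-methylbut-3-en-2-yl)chroman-4-one (racemic, the 2R,3R enantiomer drawn) | C=CC(C)(C)c1c(OCOC)cc(OCOC)c2C(=O)[C@H](O)[C@@H](c3cc(OCOC)c(OCOC)c(CC=C(C)C)c3CC=C(C)C)Oc12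
F4 | step 10 | 2-[4,5-bis(methoxymethoxy)-2,3-bis(3-methylbut-2-enyl)phenyl]-3-hydroxy-5,7-bis(methoxymethoxy)-8-(2-methylbut-3-en-2-yl)chromen-4-one | C=CC(C)(C)c1c(OCOC)cc(OCOC)c2c(=O)c(O)c(-c3cc(OCOC)c(OCOC)c(CC=C(C)C)c3CC=C(C)C)oc12
F5 | step 8 | 2-[2,3-dibromo-4,5-bis(methoxymethoxy)phenyl]-5,7-bis(methoxymethoxy)-8-(2-methylbut-3-en-2-yl)chroman-4-one (racemic) | C=CC(C)(C)c1c(OCOC)cc(OCOC)c2C(=O)CC(c3cc(OCOC)c(OCOC)c(Br)c3Br)Oc12
F6 | step 8 | 2-[2,3-dibromo-4,5-bis(methoxymethoxy)phenyl]-5,7-bis(methoxymethoxy)-8-(2-methylbut-3-en-2-yl)chromen-4-one | C=CC(C)(C)c1c(OCOC)cc(OCOC)c2c(=O)cc(-c3cc(OCOC)c(OCOC)c(Br)c3Br)oc12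
F7 | step 8 | dimethyl [2-[2,3-dibromo-4,5-bis(methoxymethoxy)phenyl]-5,7-bis(methoxymethoxy)-8-(2-methylbut-3-en-2-yl)-4-oxochromen-3-yl]boronate | C=CC(C)(C)c1c(OCOC)cc(OCOC)c2c(=O)c(B(OC)OC)c(-c3cc(OCOC)c(OCOC)c(Br)c3Br)oc12
F8 | step 6 | 1-[2-hydroxy-6-(methoxymethoxy)-4-(3-methylbut-2-enyloxy)phenyl]ethanone | CC(=O)c1c(O)cc(OCC=C(C)C)cc1OCOC
F9 | step 6 | 4-acetyl-5-hydroxy-3-(methoxymethoxy)-6-(2-methylbut-3-en-2-yl)cyclohexa-2,4-dien-1-one (racemic) | CC(=O)C1=C(O)C(C(C)(C)C=C)C(=O)C=C1OCOC
F10 | step 6 | 1-[2,4-dihydroxy-6-(methoxymethoxy)-3-(2-methylbut-3-en-2-yl)phenyl]ethanone | CC(=O)c1c(O)c(C(C)(C)C=C)c(O)cc1OCOC
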